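**Remark:** positions are numbered as in labdane (C-1 to C-20). The target is the ent-labdane (3R,5S,7R,9S,10R). In step 2 whichever antipode of the oxazaborolidinium catalyst gives the (1S) adduct is taken.

**Retrosynthetic overview**
1. Target 26 ← reduction of both ketones of enedione 25 ← C-7 oxidation and C-8 methylenation of diketone 22 ← hydroboration of the C-8/C-9 olefin of 19.
2. 19 ← Negishi union of vinyl triflate 14 (C-9) with the zinc reagent from lactone 15, which brings the whole side chain and its Z geometry.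
3. Ring A (11) ← annulation of aldehyde acid 9 with a vinylphosphonium two-carbon unit: C-3–C-4 by decarboxylative radical addition, C-1=C-2 by intramolecular Wittig.
4. 9 ← 2-methylcyclohex-2-enone 4 (ring B, bought) by asymmetric Mukaiyama–Michael addition and orthoformate trapping, which sets C-5 and C-10; ring B first, ring A second.
5. Enabling feature: on ring B a tertiary α,α-dimethyl carboxylic acid at C-5 (future C-4, gives a tertiary radical on loss of CO2) lies trans-vicinal to the non-enolisable formyl group on quaternary C-10 (future C-1), with the C-9 ketone masked as a vinyl triflate.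

Key step: step 5

**Step 1**
Reactants: 1 tert-butyl 2-methylpropanoate
Product: 3 [(1-tert-butoxy-2-methylprop-1-en-1-yl)oxy]trimethylsilane, via lithium enolate 2 (not isolated)
Conditions: LiN(iPr)2, THF, −78 °C; Me3SiCl, −78 °C → rt
Reagents that add atoms: chlorotrimethylsilane C[Si](C)(C)Cl
Why: O-silylation of the lithium ester enolate is the standard route to ketene silyl acetals; no stereocentre is formed.

**Step 2**
Reactants: 4 2-methylcyclohex-2-en-1-one; 3 ketene silyl acetal
Product: 6 tert-butyl 2-[(1S,2S)-2-(dimethoxymethyl)-2-methyl-3-oxocyclohexyl]-2-methylpropanoate, via silyl enol ether 5 (not isolated)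
Conditions: o-tolyl-CBS-oxazaborolidine·HNTf2 (20 mol %, enantiomer giving the (1S) adduct), Ph3PO, toluene, −20 °C; then HC(OMe)3, Me3SiOTf (cat.), CH2Cl2, −78 → −40 °C
Reagents that add atoms: trimethyl orthoformate COC(OC)OC
Why: Enantioselective Mukaiyama–Michael addition under chiral oxazaborolidinium activation should set C-5 by catalyst control, and Mukaiyama-type alkylation of the regiodefined silyl enol ether by the dimethoxycarbenium ion should occur anti to the bulky vicinal group, setting quaternary C-10 trans.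

**Step 3**
Reactants: 6 keto acetal ester
Product: 8 tert-butyl 2-[(1S,2R)-2-(dimethoxymethyl)-2-methyl-3-{[(trifluoromethyl)sulfonyl]oxy}cyclohex-3-en-1-yl]-2-methylpropanoate, via potassium enolate 7 (not isolated)
Conditions: KN(SiMe3)2, THF, −78 °C; PhNTf2, −78 → 0 °C
Reagents that add atoms: N-phenylbis(trifluoromethanesulfonimide) O=S(=O)(N(c1ccccc1)S(=O)(=O)C(F)(F)F)C(F)(F)F
Why: The ketone can enolise only towards C-8 because C-10 is quaternary, so enolate O-triflation should give a single vinyl triflate; no stereocentre changes.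

**Step 4**
Reactants: 8 vinyl triflate
Product: 9 2-[(1S,2R)-2-formyl-2-methyl-3-{[(trifluoromethyl)sulfonyl]oxy}cyclohex-3-en-1-yl]-2-methylpropanoic acid
Conditions: CF3CO2H/CH2Cl2 (1:4), 0 °C → rt; then H2O
Reagents that add atoms: water O
Why: Acidolysis of the tert-butyl ester and hydrolysis of the dimethyl acetal occur under the same acid, while the vinyl triflate and the non-enolisable aldehyde are inert.

**Step 5**
Reactants: 9 aldehyde acid
Product: 11 (4aR,8aR)-5,5,8a-trimethyl-3,4,4a,5,6,8a-hexahydronaphthalen-1-yl trifluoromethanesulfonate, via phosphorus ylide 10 (not isolated)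
Conditions: [Ir(dF(CF3)ppy)2(dtbbpy)]PF6 (1 mol %), Cs2CO3, vinyltriphenylphosphonium bromide, CH2Cl2 (0.02 M), blue LEDs, rt
Reagents that add atoms: vinyltriphenylphosphonium bromide C=C[P+](c1ccccc1)(c1ccccc1)c1ccccc1.[Br-]
Why: The excited trivalent iridium complex oxidises the caesium carboxylate of 9, loss of CO2 gives the tertiary C-4 radical, this adds to the terminal carbon of the vinylphosphonium salt (C-3–C-4), and the α-phosphonio radical is reduced by the divalent iridium to ylide 10, which olefinates the tethered formyl group (C-1=C-2) with loss of Ph3PO. The closest known reaction type is the photoredox decarboxylative conjunctive olefination of carboxylic acids, vinylphosphonium salts and aldehydes (Giese addition then Wittig), used here with acid and aldehyde in one molecule. Ring A closes in the Wittig step as a six-membered ring through the oxaphosphetane, which can only give the cis ring olefin. No stereocentre is created, since C-4 carries two methyl groups and the trans ring fusion is already fixed by the trans-vicinal C-5 and C-10 substituents of 9. The step needs chemoselectivity: the radical must be captured by the phosphonium salt and the ylide must olefinate before it is protonated. This is secured by the polarity match of the nucleophilic tertiary radical with the cationic acceptor, by the strained four- or five-membered rings that any intramolecular radical attack would need, and by the single, non-enolisable carbonyl group placed for six-ring closure.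

**Step 6**
Reactants: 11 bicyclic diene triflate
Product: 13 (4aS,8aR)-5,5,8a-trimethyl-6-oxo-3,4,4a,5,6,8a-hexahydronaphthalen-1-yl trifluoromethanesulfonate, via allylic alcohol 12 (not isolated)
Conditions: SeO2 (0.3 equiv), t-BuOOH, CH2Cl2, rt; then Dess–Martin periodinane, NaHCO3, CH2Cl2, rt
Reagents that add atoms: tert-butyl hydroperoxide CC(C)(C)OO; selenium dioxide O=[Se]=O (catalytic oxygen carrier)
Why: Selenium dioxide allylic oxidation (ene reaction, then 2,3-shift) returns the double bond to C-1=C-2 and oxygenates C-3, the only allylic C–H position of the electron-rich olefin; oxidation of either carbinol epimer converges on the enone.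

**Step 7**
Reactants: 13 enone
Product: 14 (4aS,8aR)-5,5,8a-trimethyl-6-oxo-3,4,4a,5,6,7,8,8a-octahydronaphthalen-1-yl trifluoromethanesulfonate
Conditions: H2 (1 atm), RhCl(PPh3)3 (10 mol %), benzene, rt
Reagents that add atoms: none
Why: Homogeneous hydrogenation with chlorotris(triphenylphosphine)rhodium should saturate the cis-disubstituted enone olefin and leave the trisubstituted, electron-poor vinyl triflate; no stereocentre is formed.

**Step 8**
Reactants: 15 4-methyl-5,6-dihydro-2H-pyran-2-one
Product: 17 methyl (2Z)-5-bromo-3-methylpent-2-enoate, via acyl bromide 16 (not isolated)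
Conditions: BBr3, CH2Cl2, 0 °C → rt; then MeOH, 0 °C
Reagents that add atoms: boron tribromide BrB(Br)Br; methanol CO
Why: Boron tribromide cleaves the lactone at the O-alkyl bond by bromide attack and methanol then esterifies the acyl bromide; the Z geometry is inherited from the ring and is not touched.

**Step 9**
Reactants: 17 bromo ester; 14 vinyl triflate
Product: 19 methyl (2Z)-3-methyl-5-[(4aS,8aR)-5,5,8a-trimethyl-6-oxo-3,4,4a,5,6,7,8,8a-octahydronaphthalen-1-yl]pent-2-enoate, via alkylzinc bromide 18 (not isolated)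
Conditions: Zn dust (activated with BrCH2CH2Br, Me3SiCl), LiCl, THF, 50 °C; then 14, PdCl2(dppf) (5 mol %), THF/NMP, 50 °C
Reagents that add atoms: none
Why: Negishi coupling of a functionalised alkylzinc halide with a vinyl triflate under a divalent palladium precatalyst tolerates the ester and the ketone and keeps the Z olefin; no stereocentre is formed.

**Step 10**
Reactants: 19 coupled olefin
Product: 21 methyl (2Z)-5-[(1S,2S,4aS,8aR)-2,6-dihydroxy-5,5,8a-trimethyldecahydronaphthalen-1-yl]-3-methylpent-2-enoate (both C-6 carbinol epimers), via alkylborane 20 (not isolated)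
Conditions: BH3·SMe2 (2.2 equiv), THF, 0 °C → rt; then H2O2, pH 7 phosphate buffer, 0 °C
Reagents that add atoms: hydrogen peroxide OO
Why: Hydroboration–oxidation places boron on the less substituted C-8 and delivers hydrogen to C-9 syn, from the face opposite the axial C-10 methyl group, which sets C-9 with the side chain equatorial; the C-3 ketone is reduced as well and is re-oxidised in step 11.

**Step 11**
Reactants: 21 diol
Product: 22 methyl (2Z)-3-methyl-5-[(1S,4aS,8aR)-5,5,8a-trimethyl-2,6-dioxodecahydronaphthalen-1-yl]pent-2-enoate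
Conditions: Dess–Martin periodinane (3 equiv), NaHCO3, CH2Cl2, rt
Reagents that add atoms: none
Why: Dess–Martin oxidation of both secondary alcohols is neutral and should leave C-9, which already has the more stable equatorial configuration.

**Step 12**
Reactants: 22 diketone
Product: 23 methyl (2Z)-3-methyl-5-[(1R,4aS,8aS)-5,5,8a-trimethyl-2-methylidene-6-oxodecahydronaphthalen-1-yl]pent-2-enoate
Conditions: Ph3PCH3Br, KN(SiMe3)2, THF, 0 °C; then 22, 0 °C → rt
Reagents that add atoms: methyltriphenylphosphonium bromide C[P+](c1ccccc1)(c1ccccc1)c1ccccc1.[Br-]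
Why: Wittig methylenation should occur at the C-8 ketone, because the C-3 ketone is neopentylic (flanked by the gem-dimethyl carbon) and reacts much more slowly; C-9 stays in its thermodynamic configuration.

**Step 13**
Reactants: 23 exocyclic olefin
Product: 25 methyl (2Z)-3-methyl-5-[(1S,4aS,8aR)-5,5,8a-trimethyl-2-methylidene-3,6-dioxodecahydronaphthalen-1-yl]pent-2-enoate, via allylic alcohol 24 (not isolated)
Conditions: SeO2 (0.5 equiv), t-BuOOH, CH2Cl2, rt; then Dess–Martin periodinane, NaHCO3, CH2Cl2, rt
Reagents that add atoms: tert-butyl hydroperoxide CC(C)(C)OO; selenium dioxide O=[Se]=O (catalytic oxygen carrier)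
Why: Selenium dioxide oxidation of an exocyclic methylene attacks the ring CH2 (C-7) and not the hindered C-9 methine; the alcohol (expected axial) is oxidised so that C-7 can be set by reduction.

**Step 14**
Reactants: 25 enedione
Product: 26 methyl (2Z)-5-[(1S,3R,4aS,6R,8aR)-3,6-dihydroxy-5,5,8a-trimethyl-2-methylidenedecahydronaphthalen-1-yl]-3-methylpent-2-enoate (target)
Conditions: NaBH4, CeCl3·7H2O, MeOH, −40 → 0 °C
Reagents that add atoms: none
Why: Luche conditions give 1,2-reduction of the enone and reduce the C-3 ketone; axial hydride delivery at both carbonyls (at C-7 from the face opposite the C-10 methyl group) should give the two equatorial alcohols, and the unsaturated ester is not reduced.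

**Compound list**
1 | tert-butyl 2-methylpropanoate | CC(C)C(=O)OC(C)(C)C | starting material
2 | lithium 1-tert-butoxy-2-methylprop-1-en-1-olate | CC(C)=C([O-])OC(C)(C)C.[Li+] | intermediate
3 | [(1-tert-butoxy-2-methylprop-1-en-1-yl)oxy]trimethylsilane | CC(C)=C(OC(C)(C)C)O[Si](C)(C)C | intermediate
4 | 2-methylcyclohex-2-en-1-one | CC1=CCCCC1=O | starting material
5 | tert-butyl 2-methyl-2-{(1S)-2-methyl-3-[(trimethylsilyl)oxy]cyclohex-2-en-1-yl}propanoate | CC1=C(O[Si](C)(C)C)CCC[C@@H]1C(C)(C)C(=O)OC(C)(C)C | intermediate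
6 | tert-butyl 2-[(1S,2S)-2-(dimethoxymethyl)-2-methyl-3-oxocyclohexyl]-2-methylpropanoate | O=C1CCC[C@H](C(C)(C)C(=O)OC(C)(C)C)[C@@]1(C)C(OC)OC | intermediate
7 | potassium enolate of 6 (enolised towards the ring CH2) | [K+].[O-]C1=CCC[C@H](C(C)(C)C(=O)OC(C)(C)C)[C@@]1(C)C(OC)OC | intermediate
8 | tert-butyl 2-[(1S,2R)-2-(dimethoxymethyl)-2-methyl-3-{[(trifluoromethyl)sulfonyl]oxy}cyclohex-3-en-1-yl]-2-methylpropanoate | O=S(=O)(OC1=CCC[C@H](C(C)(C)C(=O)OC(C)(C)C)[C@@]1(C)C(OC)OC)C(F)(F)F | intermediate
9 | 2-[(1S,2R)-2-formyl-2-methyl-3-{[(trifluoromethyl)sulfonyl]oxy}cyclohex-3-en-1-yl]-2-methylpropanoic acid | O=C[C@@]1(C)C(OS(=O)(=O)C(F)(F)F)=CCC[C@@H]1C(C)(C)C(=O)O | intermediate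
10 | {3-[(1R,2R)-2-formyl-2-methyl-3-{[(trifluoromethyl)sulfonyl]oxy}cyclohex-3-en-1-yl]-3-methylbutylidene}triphenylphosphorane | O=C[C@@]1(C)C(OS(=O)(=O)C(F)(F)F)=CCC[C@@H]1C(C)(C)CC=P(c1ccccc1)(c1ccccc1)c1ccccc1 | intermediate
11 | (4aR,8aR)-5,5,8a-trimethyl-3,4,4a,5,6,8a-hexahydronaphthalen-1-yl trifluoromethanesulfonate | FC(F)(F)S(=O)(=O)OC1=CCC[C@@H]2C(C)(C)CC=C[C@@]12C | intermediate
12 | 6-hydroxy derivative of 11 (allylic alcohol, either carbinol epimer; ring fusion as in 11) | FC(F)(F)S(=O)(=O)OC1=CCC[C@@H]2C(C)(C)C(O)C=C[C@@]12C | intermediate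
13 | (4aS,8aR)-5,5,8a-trimethyl-6-oxo-3,4,4a,5,6,8a-hexahydronaphthalen-1-yl trifluoromethanesulfonate | FC(F)(F)S(=O)(=O)OC1=CCC[C@@H]2C(C)(C)C(=O)C=C[C@@]12C | intermediate
14 | (4aS,8aR)-5,5,8a-trimethyl-6-oxo-3,4,4a,5,6,7,8,8a-octahydronaphthalen-1-yl trifluoromethanesulfonate | FC(F)(F)S(=O)(=O)OC1=CCC[C@@H]2C(C)(C)C(=O)CC[C@@]12C | intermediate
15 | 4-methyl-5,6-dihydro-2H-pyran-2-one | CC1=CC(=O)OCC1 | starting material
16 | (2Z)-5-bromo-3-methylpent-2-enoyl bromide | BrCC/C(C)=C\C(Br)=O | intermediate
17 | methyl (2Z)-5-bromo-3-methylpent-2-enoate | BrCC/C(C)=C\C(=O)OC | intermediate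
18 | bromo[(3Z)-5-methoxy-3-methyl-5-oxopent-3-en-1-yl]zinc | Br[Zn]CC/C(C)=C\C(=O)OC | intermediate
19 | methyl (2Z)-3-methyl-5-[(4aS,8aR)-5,5,8a-trimethyl-6-oxo-3,4,4a,5,6,7,8,8a-octahydronaphthalen-1-yl]pent-2-enoate | C1(CC/C(C)=C\C(=O)OC)=CCC[C@@H]2C(C)(C)C(=O)CC[C@@]12C | intermediate
20 | C-8 alkylborane of 19 with the C-3 oxygen as borinate (boron and H-9 on the face opposite the C-10 methyl; C-3 either epimer) | B[C@H]1CC[C@@H]2C(C)(C)C(OB)CC[C@@]2(C)[C@@H]1CC/C(C)=C\C(=O)OC | intermediate
21 | methyl (2Z)-5-[(1S,2S,4aS,8aR)-2,6-dihydroxy-5,5,8a-trimethyldecahydronaphthalen-1-yl]-3-methylpent-2-enoate (both C-6 epimers) | O[C@H]1CC[C@@H]2C(C)(C)C(O)CC[C@@]2(C)[C@@H]1CC/C(C)=C\C(=O)OC | intermediate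
22 | methyl (2Z)-3-methyl-5-[(1S,4aS,8aR)-5,5,8a-trimethyl-2,6-dioxodecahydronaphthalen-1-yl]pent-2-enoate | O=C1CC[C@@H]2C(C)(C)C(=O)CC[C@@]2(C)[C@@H]1CC/C(C)=C\C(=O)OC | intermediate
23 | methyl (2Z)-3-methyl-5-[(1R,4aS,8aS)-5,5,8a-trimethyl-2-methylidene-6-oxodecahydronaphthalen-1-yl]pent-2-enoate | C=C1CC[C@@H]2C(C)(C)C(=O)CC[C@@]2(C)[C@@H]1CC/C(C)=C\C(=O)OC | intermediate
24 | methyl (2Z)-5-[(1S,3S,4aS,8aS)-3-hydroxy-5,5,8a-trimethyl-2-methylidene-6-oxodecahydronaphthalen-1-yl]-3-methylpent-2-enoate (axial alcohol drawn; either epimer is carried on) | C=C1[C@@H](O)C[C@@H]2C(C)(C)C(=O)CC[C@@]2(C)[C@@H]1CC/C(C)=C\C(=O)OC | intermediate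
25 | methyl (2Z)-3-methyl-5-[(1S,4aS,8aR)-5,5,8a-trimethyl-2-methylidene-3,6-dioxodecahydronaphthalen-1-yl]pent-2-enoate | C=C1C(=O)C[C@@H]2C(C)(C)C(=O)CC[C@@]2(C)[C@@H]1CC/C(C)=C\C(=O)OC | intermediate
26 | methyl (2Z)-5-[(1S,3R,4aS,6R,8aR)-3,6-dihydroxy-5,5,8a-trimethyl-2-methylidenedecahydronaphthalen-1-yl]-3-methylpent-2-enoate | C=C1[C@H](O)C[C@@H]2C(C)(C)[C@H](O)CC[C@@]2(C)[C@@H]1CC/C(C)=C\C(=O)OC | target

**Step count and risks**
Total steps: 14. Longest linear sequence: 13 (steps 1–7 and 9–14); step 8 is a one-step side branch.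

Steps most likely to fail:

1. Step 5. The acid and aldehyde of 9 may rest as the ring-closed lactol, or the ylide may be protonated before it olefinates, so that radical generation or ring closure stalls. Fallback by known stepwise chemistry, from 9 back to 11: 9 is converted with N-hydroxyphthalimide and diisopropylcarbodiimide into the N-acyloxyphthalimide F1. Reductive decarboxylative Giese addition of F1 to phenyl vinyl sulfone ([Ru(bpy)3]Cl2, Hantzsch ester, iPr2NEt, blue LEDs) gives the sulfone aldehyde F2. Intramolecular Julia reaction (LiN(SiMe3)2, THF, −78 °C, then Ac2O) closes ring A as the β-acetoxy sulfone F3. Reductive elimination with sodium amalgam gives 11.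

2. Step 2. Enantioface control may erode with the α-methyl enone, and the hindered silyl enol ether may alkylate slowly. Fallback, from 3 back to 5: 3 is added under (S)-o-tolyl-CBS-oxazaborolidine·HNTf2 catalysis to cyclohex-2-en-1-one (O=C1C=CCCC1), the substrate class with direct precedent, to give the silyl enol ether F4. MeLi then MeI gives the trans 2-methyl ketone F5. Thermodynamic silylation (Me3SiCl, NaI, Et3N, MeCN) gives the tetrasubstituted silyl enol ether 5, which is treated with the orthoformate as in step 2.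

3. Step 10. The hindered trisubstituted olefin may hydroborate slowly, so that borane begins to reduce the unsaturated ester. Fallback without borane, from 19 back to 22: dihydroxylation (OsO4 cat., N-methylmorpholine N-oxide) from the face opposite the C-10 methyl gives the diol F6. Dess–Martin oxidation of the secondary alcohol gives the α-hydroxy ketone F7. SmI2 (THF/MeOH, −78 °C) removes the tertiary hydroxyl and gives 22, with C-9 settling in its equatorial configuration.

**Further compounds**
F1 | step 5 | 1,3-dioxoisoindolin-2-yl ester of 9 (N-acyloxyphthalimide) | O=C[C@@]1(C)C(OS(=O)(=O)C(F)(F)F)=CCC[C@@H]1C(C)(C)C(=O)ON1C(=O)c2ccccc2C1=O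
F2 | step 5 | 9 with CO2H replaced by CH2CH2SO2Ph (sulfone aldehyde) | O=C[C@@]1(C)C(OS(=O)(=O)C(F)(F)F)=CCC[C@@H]1C(C)(C)CCS(=O)(=O)c1ccccc1
F3 | step 5 | 8-acetoxy-7-(phenylsulfonyl) derivative of the saturated ring A analogue of 11 (naphthalene numbering; epimers at both new centres) | FC(F)(F)S(=O)(=O)OC1=CCC[C@@H]2C(C)(C)CC(S(=O)(=O)c3ccccc3)C(OC(C)=O)[C@@]12C
F4 | step 2 | tert-butyl 2-methyl-2-{(1S)-3-[(trimethylsilyl)oxy]cyclohex-2-en-1-yl}propanoate | C[Si](C)(C)OC1=C[C@@H](C(C)(C)C(=O)OC(C)(C)C)CCC1
F5 | step 2 | tert-butyl 2-methyl-2-[trans-2-methyl-3-oxocyclohexyl]propanoate (C-5 as in 6) | O=C1CCC[C@H](C(C)(C)C(=O)OC(C)(C)C)[C@H]1C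
F6 | step 10 | 8,9-cis-diol of 19 (both hydroxyls on the face opposite the C-10 methyl) | O[C@H]1CC[C@@H]2C(C)(C)C(=O)CC[C@@]2(C)[C@]1(O)CC/C(C)=C\C(=O)OC
F7 | step 10 | 9-hydroxy-3,8-diketone | O=C1CC[C@@H]2C(C)(C)C(=O)CC[C@@]2(C)[C@]1(O)CC/C(C)=C\C(=O)OC
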